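A small charge comes first: the protic impurity is 2.00% of the starting material. We follow one molecule of starting material through its forks.

| setting | zeta | beta | alpha | eta |
|---|---|---|---|---|
| starting material | 5.0 mM | 5.0 mM (fed, over 40.0 s) | 5.0 mM | 5.0 mM |
| partner | 4.00 equiv | 4.00 equiv | 4.00 equiv | 4.00 equiv (fed, over 40.0 s) |
| protic impurity | 0.100 mM | 0.100 mM | 0.100 mM | 0.100 mM |
| time | 50 s | 50 s |  | 50 s |
| remark | everything together in a closed stirred flask, run for 50 s | all but starting material at the start; starting material goes in evenly over 40.0 s, the run ends at 50 s | one stirred flow tank at steady state, fed with the mixture as stated, mean residence time 50 s | a stirred flask in which partner is dosed at a steady rate over 40.0 s without added volume, worked up at 50 s |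

    starting material + partner → target, rate k1*[starting material]*[partner]^1.5 (k1 = 15 /M^1.5/s)
    starting material + protic impurity → quenched substrate (k2 = 4400 /M/s)
    target ⇌ isomer of the product (K3 = 1.6, k3 = 0.021 /s)

- the stated concentrations are those of everything mixed, before any reaction; amounts are the same in each set-up
- the feed brings no volume worth counting
- run time (zeta): 50 s

* the set-up with the highest amount of target at the outlet or at the end, in percent of the starting material put in ("none" if the first two lie within 2 percentage points) (zeta / beta / alpha / eta / none)
* amount of target at the outlet or at the end, in percent of the starting material put in, zeta
* amount of target at the outlet or at the end, in percent of the starting material put in, beta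
* amount of target at the outlet or at the end, in percent of the starting material put in, alpha
* amount of target at the outlet or at the end, in percent of the starting material put in, eta

At the first fork, does our molecule meet impurity or partner? At the charges, impurity takes a molecule of starting material at 0.440 /s, and partner takes it at 0.0424 /s. This is a pseudo-first-order rate, one that treats partner as held at its charge. Impurity is about ten times quicker, so we book its charge as lost starting material and go on.

Once target forms, does it last? Target turns into isomer at 0.021 /s per molecule, so forming target runs 2.02 times as fast as losing it. We carry this ratio of forming rate to loss rate as the race ratio ρ. It is not large, so the two clocks run side by side.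

How much time does each set-up give the molecule, then? In zeta it has 50 s, or 2.12 forming lifetimes, so starting material still profits from time. In beta, the average molecule enters at 20.0 s and has 30.0 s. That is 1.27 forming lifetimes in beta. In eta, the forming rate climbs with dosed partner, so the dosing period counts as 0.400 of its length, giving 1.10 forming lifetimes, fewer than zeta's. In alpha, the tank works at its outlet level, so with partner held, 32.1% of the starting material stays, more than the 12.0% in zeta. Time also turns target into isomer, and this count does not weigh that, so zeta as best is our judgement, given without percentages.

The forecast also names zeta, with 48.7% for zeta, 44.3% for beta, 37.3% for alpha and 44.1% for eta. From its hand stepping it concludes: “Batch wins, by more than 2 points.”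

The simulation gives zeta as best, with 48.8% for zeta, 44.3% for beta, 37.4% for alpha and 43.9% for eta. In beta at 50.0 s, starting material halves by forming target in 21 s and target halves by the forward step in 33 s, a race ratio of 1.57, with 36.3% of the starting material still there. The neighbour of beta with 16.0 equiv of partner has a race ratio at its charge of 16.2 and ends with 0.36% of the starting material and 63.7% as target.

(All constants were set for the occasion.)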